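**Retrosynthetic overview**

1. 21 ⇐ 19 (ester hydrolysis) ⇐ 17 by a one-flask relay: the pyran ring is closed through the C4–C4a bond (gold-catalysed 6-endo-dig hydroarylation of the aryl 1,1-dimethylpropargyl ether), then the flat phloroglucinol ring is dearomatized by asymmetric prenylation at C8 (zerovalent palladium, chiral diphosphine).
2. Enabling feature: in 17 the benzophenone ring has a single C–H carbon (future C4a), ortho to the ether oxygen (future O1) that carries the alkyne and flanked by the hydroxyl-bearing C5. It alone can close the six-membered pyran ring and rearomatize, and once it is used C8 (between O1 and the C7 hydroxyl, bearing the side chain) is the only alkyl-substituted nucleophilic ring carbon left.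
3. 17 ⇐ 16 (etherification of the phenol para to the benzoyl group) ⇐ 9 + 7 (aryllithium alkylation, Weinreb benzoylation, cross-metathesis with methyl methacrylate, MOM removal).
4. 7 ⇐ 1 + 2 (Evans deconjugative allylation sets C5 of the side chain).
5. Ring order: the carbocycle is bought with phloroglucinol 8; the pyran ring is the only ring formed (step 10) and the carbocycle is dearomatized in the same operation.

Key step: step 10

Assumption: the enolized acyl-triketone of 19–21 is written as the one tautomer of the target SMILES (the tautomers interconvert), and the sense of induction of the (R,R)-diphosphine in step 10 is provisional, its enantiomer being used if the 8R epimer predominates.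

**Route**

Step 1
Reactants: 1 (S)-4-benzyl-1,3-oxazolidin-2-one; 2 3-methylbut-2-enoyl chloride
Product: 4 (S)-4-benzyl-3-(3-methylbut-2-enoyl)-1,3-oxazolidin-2-one, via lithium oxazolidinide 3 (not isolated)
Conditions: n-BuLi, THF, −78 °C; then 2, −78 → 0 °C
Reagents that add atoms: none
Why: N-acylation of the lithiated oxazolidinone by the acid chloride is the standard preparation of an Evans imide and forms no stereocentre.

Step 2
Reactants: 4 (S)-4-benzyl-3-(3-methylbut-2-enoyl)-1,3-oxazolidin-2-one
Product: 6 (S)-4-benzyl-3-[(2S)-2-(prop-1-en-2-yl)pent-4-enoyl]-1,3-oxazolidin-2-one, via sodium dienolate 5 (not isolated)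
Conditions: NaN(SiMe3)2, THF, −78 °C; allyl bromide, −78 → −40 °C
Reagents that add atoms: allyl bromide, C=CCBr
Why: γ-deprotonation of the s-cis enoyl imide gives the chelated sodium (Z)-dienolate, which is alkylated at the α-carbon on the face opposite the benzyl group (Evans asymmetric alkylation in its deconjugative form), setting the (S) centre that becomes C5 of the side chain.

Step 3
Reactants: 6 (S)-4-benzyl-3-[(2S)-2-(prop-1-en-2-yl)pent-4-enoyl]-1,3-oxazolidin-2-one
Product: 7 (2S)-2-(prop-1-en-2-yl)pent-4-en-1-ol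
Conditions: LiBH4, MeOH (1 equiv), Et2O, 0 °C
Reagents that add atoms: none
Why: reductive cleavage of the Evans auxiliary with LiBH4 gives the primary alcohol, returns the auxiliary and leaves the stereocentre intact because hydride attack on the imide carbonyl is faster than enolization.

Step 4
Reactants: 8 phloroglucinol (benzene-1,3,5-triol)
Product: 9 1,3,5-tris(methoxymethoxy)benzene
Conditions: NaH, DMF, 0 °C; MOMCl, 0 °C → rt
Reagents that add atoms: chloromethyl methyl ether, COCCl
Why: threefold Williamson-type O-alkylation of the phenoxide by the hard electrophile MOMCl installs the acetal groups that direct both later ortho-lithiations.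

Step 5
Reactants: 7 (2S)-2-(prop-1-en-2-yl)pent-4-en-1-ol; 9 1,3,5-tris(methoxymethoxy)benzene
Product: 12 1,3,5-tris(methoxymethoxy)-2-[(2R)-2-(prop-1-en-2-yl)pent-4-en-1-yl]benzene, via alkyl triflate 10 (not isolated), via aryllithium 11 (not isolated)
Conditions: 7, Tf2O, 2,6-lutidine, CH2Cl2, −78 °C, then hexane, filtration and solvent exchange to THF; 9 (1.5 equiv), n-BuLi, THF, 0 °C, then the triflate solution, −78 → 0 °C
Reagents that add atoms: none
Why: directed ortho-lithiation between two MOM ethers gives a chelated aryllithium that displaces the primary triflate in an SN2 alkylation, forming the aryl–CH2 bond without involving the β stereocentre (its descriptor changes from S to R only through the CIP priorities).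

Step 6
Reactants: 12 1,3,5-tris(methoxymethoxy)-2-[(2R)-2-(prop-1-en-2-yl)pent-4-en-1-yl]benzene
Product: 14 {2,4,6-tris(methoxymethoxy)-3-[(2R)-2-(prop-1-en-2-yl)pent-4-en-1-yl]phenyl}(phenyl)methanone, via aryllithium 13 (not isolated)
Conditions: n-BuLi, THF, 0 °C; PhC(O)N(OMe)Me, −78 → 0 °C
Reagents that add atoms: N-methoxy-N-methylbenzamide, CON(C)C(=O)c1ccccc1
Why: a second directed ortho-lithiation takes place at a ring C–H flanked by two MOM ethers (the two such positions are equivalent) and the aryllithium is acylated through a stable chelate (Weinreb ketone synthesis), so over-addition is avoided.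

Step 7
Reactants: 14 {2,4,6-tris(methoxymethoxy)-3-[(2R)-2-(prop-1-en-2-yl)pent-4-en-1-yl]phenyl}(phenyl)methanone
Product: 15 methyl (2E,5R)-5-{[3-benzoyl-2,4,6-tris(methoxymethoxy)phenyl]methyl}-2,6-dimethylhepta-2,6-dienoate
Conditions: methyl methacrylate (10 equiv), second-generation Hoveyda–Grubbs catalyst (C31H38Cl2N2ORu, 5 mol%), CH2Cl2, 40 °C
Reagents that add atoms: methyl methacrylate, C=C(C)C(=O)OC
Why: olefin cross-metathesis of the monosubstituted alkene with excess methacrylate should give the trisubstituted (E)-enoate under thermodynamic control, while the hindered 1,1-disubstituted isopropenyl group stays out of the catalytic cycle.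

Step 8
Reactants: 15 methyl (2E,5R)-5-{[3-benzoyl-2,4,6-tris(methoxymethoxy)phenyl]methyl}-2,6-dimethylhepta-2,6-dienoate
Product: 16 methyl (2E,5R)-5-[(3-benzoyl-2,4,6-trihydroxyphenyl)methyl]-2,6-dimethylhepta-2,6-dienoate
Conditions: 3 M HCl, MeOH, rt
Reagents that add atoms: none
Why: acid-catalysed acetal exchange with methanol removes the three MOM ethers under conditions mild enough to leave the isopropenyl group and the methyl ester untouched.

Step 9
Reactants: 16 methyl (2E,5R)-5-[(3-benzoyl-2,4,6-trihydroxyphenyl)methyl]-2,6-dimethylhepta-2,6-dienoate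
Product: 17 methyl (2E,5R)-5-({3-benzoyl-2,4-dihydroxy-6-[(2-methylbut-3-yn-2-yl)oxy]phenyl}methyl)-2,6-dimethylhepta-2,6-dienoate
Conditions: 3-chloro-3-methylbut-1-yne, CuCl2·2H2O (1 mol%), DBU, MeCN, 0 °C
Reagents that add atoms: 3-chloro-3-methylbut-1-yne, C#CC(C)(C)Cl
Why: copper-catalysed propargylic substitution (through a copper acetylide/allenylidene) should etherify the most acidic phenol, the one para to the benzoyl group, because the two ortho hydroxyls are tied up in hydrogen bonds to the ketone.

Step 10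
Reactants: 17 methyl (2E,5R)-5-({3-benzoyl-2,4-dihydroxy-6-[(2-methylbut-3-yn-2-yl)oxy]phenyl}methyl)-2,6-dimethylhepta-2,6-dienoate
Product: 19 methyl (2E,5R)-5-{[(8S)-6-benzoyl-7-hydroxy-2,2-dimethyl-8-(3-methylbut-2-en-1-yl)-5-oxo-5,8-dihydro-2H-chromen-8-yl]methyl}-2,6-dimethylhepta-2,6-dienoate, via chromene 18 (not isolated)
Conditions: Ph3PAuNTf2 (2 mol%), CH2Cl2, rt; then Cs2CO3, 3-methylbut-2-en-1-yl acetate, Pd2(dba)3·CHCl3 (2.5 mol%), (1R,2R)-N,N'-bis[2-(diphenylphosphino)benzoyl]cyclohexane-1,2-diamine (8 mol%), rt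
Reagents that add atoms: 3-methylbut-2-en-1-yl acetate, CC(C)=CCOC(C)=O
Why: Ph3PAuNTf2 π-activates the terminal alkyne of 17, the single ring C–H carbon (future C4a) attacks the terminal alkyne carbon (future C4) in a Friedel–Crafts manner and rearomatization with protodeauration gives chromene 18, after which base, prenyl acetate and the zerovalent palladium–diphosphine catalyst added to the same flask form a cationic π-prenyl palladium complex that is attacked at its CH2 terminus by C8 of the caesium phenoxide, so that the ring is dearomatized. The closest known reaction types are the gold-catalysed intramolecular hydroarylation of aryl 1,1-dimethylpropargyl ethers to 2,2-dimethyl-2H-chromenes and the palladium-catalysed asymmetric allylic dearomatization of phenols (Tsuji–Trost type). The pyran ring, the only ring closed, forms in the 6-endo-dig mode through the new C4–C4a bond, the gem-dimethyl group shielding the internal alkyne carbon against the 5-exo alternative. The new quaternary stereocentre C8 is controlled by the chiral diphosphine on palladium, which differentiates the two faces of the planar phenoxide whose flanks (hydroxyl-bearing C7 and pyran oxygen O1) are different, while the remote C5 centre only makes the two possible products diastereomers. The ring closure needs site selectivity between the two carbons ortho to O1, secured because the other one carries the side chain and cannot rearomatize, and the prenylation needs C8 rather than C4a, C6 or oxygen, secured because the ring closure has used up the only ring C–H, attack at C4a would take the new C3=C4 bond out of conjugation, C6 carries the benzoyl group and O-prenyl ethers of these acidic phenols re-ionize under the catalyst. The gold catalyst is quenched by the base and the phosphine before the second stage, so the two cycles should not interfere.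

Step 11
Reactants: 19 methyl (2E,5R)-5-{[(8S)-6-benzoyl-7-hydroxy-2,2-dimethyl-8-(3-methylbut-2-en-1-yl)-5-oxo-5,8-dihydro-2H-chromen-8-yl]methyl}-2,6-dimethylhepta-2,6-dienoate
Product: 21 (2E,5R)-5-{[(8S)-6-benzoyl-7-hydroxy-2,2-dimethyl-8-(3-methylbut-2-en-1-yl)-5-oxo-5,8-dihydro-2H-chromen-8-yl]methyl}-2,6-dimethylhepta-2,6-dienoic acid, via dilithium salt 20 (not isolated)
Conditions: LiOH·H2O, THF/MeOH/H2O, 40 °C; then 1 M HCl, 0 °C
Reagents that add atoms: lithium hydroxide, [Li+].[OH-]
Why: saponification of the methyl ester (BAc2) proceeds on the polyanion, in which the enolized triketone is protected as its enolate against retro-Claisen cleavage, and acidification returns the acid without touching either stereocentre.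

**Compound list**

1 | (S)-4-benzyl-1,3-oxazolidin-2-one | O=C1N[C@@H](Cc2ccccc2)CO1 | starting material
2 | 3-methylbut-2-enoyl chloride | CC(C)=CC(=O)Cl | starting material
3 | lithium (4S)-4-benzyl-2-oxo-1,3-oxazolidin-3-ide | [Li+].O=C1[N-][C@@H](Cc2ccccc2)CO1 | intermediate
4 | (S)-4-benzyl-3-(3-methylbut-2-enoyl)-1,3-oxazolidin-2-one | CC(C)=CC(=O)N1[C@@H](Cc2ccccc2)COC1=O | intermediate
5 | sodium (1Z)-1-[(4S)-4-benzyl-2-oxo-1,3-oxazolidin-3-yl]-3-methylbuta-1,3-dien-1-olate | [Na+].[O-]/C(=C\C(C)=C)N1[C@@H](Cc2ccccc2)COC1=O | intermediate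
6 | (S)-4-benzyl-3-[(2S)-2-(prop-1-en-2-yl)pent-4-enoyl]-1,3-oxazolidin-2-one | C=C(C)[C@H](CC=C)C(=O)N1[C@@H](Cc2ccccc2)COC1=O | intermediate
7 | (2S)-2-(prop-1-en-2-yl)pent-4-en-1-ol | C=C(C)[C@H](CC=C)CO | intermediate
8 | phloroglucinol (benzene-1,3,5-triol) | Oc1cc(O)cc(O)c1 | starting material
9 | 1,3,5-tris(methoxymethoxy)benzene | COCOc1cc(OCOC)cc(OCOC)c1 | intermediate
10 | (2S)-2-(prop-1-en-2-yl)pent-4-en-1-yl trifluoromethanesulfonate | C=C(C)[C@H](CC=C)COS(=O)(=O)C(F)(F)F | intermediate
11 | [2,4,6-tris(methoxymethoxy)phenyl]lithium | [Li]c1c(OCOC)cc(OCOC)cc1OCOC | intermediate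
12 | 1,3,5-tris(methoxymethoxy)-2-[(2R)-2-(prop-1-en-2-yl)pent-4-en-1-yl]benzene | C=C(C)[C@H](CC=C)Cc1c(OCOC)cc(OCOC)cc1OCOC | intermediate
13 | {2,4,6-tris(methoxymethoxy)-3-[(2R)-2-(prop-1-en-2-yl)pent-4-en-1-yl]phenyl}lithium | C=C(C)[C@H](CC=C)Cc1c(OCOC)cc(OCOC)c([Li])c1OCOC | intermediate
14 | {2,4,6-tris(methoxymethoxy)-3-[(2R)-2-(prop-1-en-2-yl)pent-4-en-1-yl]phenyl}(phenyl)methanone | C=C(C)[C@H](CC=C)Cc1c(OCOC)cc(OCOC)c(C(=O)c2ccccc2)c1OCOC | intermediate
15 | methyl (2E,5R)-5-{[3-benzoyl-2,4,6-tris(methoxymethoxy)phenyl]methyl}-2,6-dimethylhepta-2,6-dienoate | C=C(C)[C@H](C/C=C(\C)C(=O)OC)Cc1c(OCOC)cc(OCOC)c(C(=O)c2ccccc2)c1OCOC | intermediate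
16 | methyl (2E,5R)-5-[(3-benzoyl-2,4,6-trihydroxyphenyl)methyl]-2,6-dimethylhepta-2,6-dienoate | C=C(C)[C@H](C/C=C(\C)C(=O)OC)Cc1c(O)cc(O)c(C(=O)c2ccccc2)c1O | intermediate
17 | methyl (2E,5R)-5-({3-benzoyl-2,4-dihydroxy-6-[(2-methylbut-3-yn-2-yl)oxy]phenyl}methyl)-2,6-dimethylhepta-2,6-dienoate | C=C(C)[C@H](C/C=C(\C)C(=O)OC)Cc1c(OC(C)(C)C#C)cc(O)c(C(=O)c2ccccc2)c1O | intermediate
18 | methyl (2E,5R)-5-[(6-benzoyl-5,7-dihydroxy-2,2-dimethyl-2H-chromen-8-yl)methyl]-2,6-dimethylhepta-2,6-dienoate | C=C(C)[C@H](C/C=C(\C)C(=O)OC)Cc1c(O)c(C(=O)c2ccccc2)c(O)c2c1OC(C)(C)C=C2 | intermediate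
19 | methyl (2E,5R)-5-{[(8S)-6-benzoyl-7-hydroxy-2,2-dimethyl-8-(3-methylbut-2-en-1-yl)-5-oxo-5,8-dihydro-2H-chromen-8-yl]methyl}-2,6-dimethylhepta-2,6-dienoate | C=C(C)[C@H](C/C=C(\C)C(=O)OC)C[C@@]1(CC=C(C)C)C(O)=C(C(=O)c2ccccc2)C(=O)C2=C1OC(C)(C)C=C2 | intermediate
20 | dilithium enolate carboxylate of 21 | [Li+].[Li+].C=C(C)[C@H](C/C=C(\C)C(=O)[O-])C[C@@]1(CC=C(C)C)C([O-])=C(C(=O)c2ccccc2)C(=O)C2=C1OC(C)(C)C=C2 | intermediate
21 | (2E,5R)-5-{[(8S)-6-benzoyl-7-hydroxy-2,2-dimethyl-8-(3-methylbut-2-en-1-yl)-5-oxo-5,8-dihydro-2H-chromen-8-yl]methyl}-2,6-dimethylhepta-2,6-dienoic acid | C=C(C)[C@H](C/C=C(\C)C(=O)O)C[C@@]1(CC=C(C)C)C(O)=C(C(=O)c2ccccc2)C(=O)C2=C1OC(C)(C)C=C2 | target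

**Step count and risks**

Total step count: 11. Longest linear sequence: 10 steps (from 1 through steps 1, 2, 3 and 5 to 11).

Steps most likely to fail:

Step 10. In the second stage the prenyl group may be delivered to a phenolic oxygen or to C4a instead of C8, or to C8 with poor facial selectivity, and residual gold may disturb the palladium cycle. The fallback sets out from 17: the gold-catalysed ring closure is run alone and chromene 18 is isolated. Its dilithium phenoxide (LiN(SiMe3)2, toluene, 0 °C) is then C-alkylated with prenyl bromide in a classical alkylative dearomatization through a contact ion pair. This is not face-selective and should give 19 together with its C8 epimer, methyl (2E,5R)-5-{[(8R)-6-benzoyl-7-hydroxy-2,2-dimethyl-8-(3-methylbut-2-en-1-yl)-5-oxo-5,8-dihydro-2H-chromen-8-yl]methyl}-2,6-dimethylhepta-2,6-dienoate F1. Because the C5 centre is fixed the two are diastereomers and are separated by chromatography; the route is rejoined at 19.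

Step 5. The SN2 displacement at the β-branched carbon may be slow, with elimination of the triflate or proton transfer to the aryllithium taking over. The fallback sets out from 7 and 9 and replaces the alkylation by a B-alkyl Suzuki–Miyaura coupling. Alcohol 7 is converted (I2, PPh3, imidazole, CH2Cl2) into (3S)-3-(iodomethyl)-2-methylhexa-1,5-diene F2. Arene 9 is brominated (NBS, MeCN, 0 °C) to 2-bromo-1,3,5-tris(methoxymethoxy)benzene F3. Lithium–iodine exchange on F2 (t-BuLi, Et2O, −78 °C) and trapping with 9-methoxy-9-borabicyclo[3.3.1]nonane gives lithium B-methoxy-B-[(2S)-2-(prop-1-en-2-yl)pent-4-en-1-yl]-9-borabicyclo[3.3.1]nonan-9-uide F4. This is coupled with F3 (Pd(OAc)2, SPhos, K3PO4, THF/H2O, 50 °C), and the route is rejoined at 12.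

Step 9. The etherification may show poor site selectivity among the three phenols, and reaction at an ortho hydroxyl would lead on to the linear chromene. The fallback sets out from 16 and differentiates the phenols by protection. Peracetylation (Ac2O, pyridine) gives methyl (2E,5R)-5-{[2,4,6-tris(acetyloxy)-3-benzoylphenyl]methyl}-2,6-dimethylhepta-2,6-dienoate F5. Selective thiolysis of the acetate para to the benzoyl group (PhSH, imidazole, N-methylpyrrolidone, 0 °C; the most acidic phenol is the best leaving group) gives methyl (2E,5R)-5-{[2,4-bis(acetyloxy)-3-benzoyl-6-hydroxyphenyl]methyl}-2,6-dimethylhepta-2,6-dienoate F6. Its single free phenol is etherified under the conditions of step 9 to methyl (2E,5R)-5-({2,4-bis(acetyloxy)-3-benzoyl-6-[(2-methylbut-3-yn-2-yl)oxy]phenyl}methyl)-2,6-dimethylhepta-2,6-dienoate F7. Methanolysis of the two acetates (K2CO3, MeOH, 0 °C) rejoins the route at 17.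

**Further compounds**

F1 | step 10 | methyl (2E,5R)-5-{[(8R)-6-benzoyl-7-hydroxy-2,2-dimethyl-8-(3-methylbut-2-en-1-yl)-5-oxo-5,8-dihydro-2H-chromen-8-yl]methyl}-2,6-dimethylhepta-2,6-dienoate | C=C(C)[C@H](C/C=C(\C)C(=O)OC)C[C@]1(CC=C(C)C)C(O)=C(C(=O)c2ccccc2)C(=O)C2=C1OC(C)(C)C=C2
F2 | step 5 | (3S)-3-(iodomethyl)-2-methylhexa-1,5-diene | C=C(C)[C@H](CC=C)CI
F3 | step 5 | 2-bromo-1,3,5-tris(methoxymethoxy)benzene | COCOc1cc(OCOC)c(Br)c(OCOC)c1
F4 | step 5 | lithium B-methoxy-B-[(2S)-2-(prop-1-en-2-yl)pent-4-en-1-yl]-9-borabicyclo[3.3.1]nonan-9-uide | [Li+].C=C(C)[C@H](CC=C)C[B-]1(OC)C2CCCC1CCC2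
F5 | step 9 | methyl (2E,5R)-5-{[2,4,6-tris(acetyloxy)-3-benzoylphenyl]methyl}-2,6-dimethylhepta-2,6-dienoate | C=C(C)[C@H](C/C=C(\C)C(=O)OC)Cc1c(OC(C)=O)cc(OC(C)=O)c(C(=O)c2ccccc2)c1OC(C)=O
F6 | step 9 | methyl (2E,5R)-5-{[2,4-bis(acetyloxy)-3-benzoyl-6-hydroxyphenyl]methyl}-2,6-dimethylhepta-2,6-dienoate | C=C(C)[C@H](C/C=C(\C)C(=O)OC)Cc1c(O)cc(OC(C)=O)c(C(=O)c2ccccc2)c1OC(C)=O
F7 | step 9 | methyl (2E,5R)-5-({2,4-bis(acetyloxy)-3-benzoyl-6-[(2-methylbut-3-yn-2-yl)oxy]phenyl}methyl)-2,6-dimethylhepta-2,6-dienoate | C=C(C)[C@H](C/C=C(\C)C(=O)OC)Cc1c(OC(C)(C)C#C)cc(OC(C)=O)c(C(=O)c2ccccc2)c1OC(C)=O
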